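## Structural features

The target is a tetrahydrofuran, numbered here O1, C2, C3, C4, C5. C2 carries ring A (3,4,5-trimethoxyphenyl), C3 a hydroxymethyl group, C4 a benzyl group whose arene is ring B (3-hydroxy-4,5-dimethoxyphenyl), and C5 is an unsubstituted methylene. The stereocentres C2 (R), C3 (S) and C4 (S) are contiguous: ring A and the hydroxymethyl group are trans across C2–C3, and the hydroxymethyl and benzyl groups are cis across C3–C4. The cis C3/C4 pair is the more crowded arrangement, and neither carbon has a carbonyl or heteroatom through which it could be corrected later, so both must be set kinetically and together. The fragile points are the C2–O1 bond (a benzylic ether of an electron-rich arene, open to acid ionisation and hydrogenolysis), the free phenol of ring B, and the two oxygenated rings. Only the phenol and the primary alcohol need protection. The key step uses three facts: C5 is a bare CH2 between O1 and C4, C3 and C4 each carry one hydrogen, and C2 carries oxygen. C5 can therefore be carbon monoxide inserted at C4 of a C3=C4 alkene and trapped by the C2 hydroxyl, with the alkene geometry and the C2 carbinol encoding the relative configuration.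

## Logic of the disconnections

15 to 14: the two O–Si bonds (ring B phenol and the CH2O on C3) are cut. The phenol cannot be carried free through ylide, hydride and organochromium chemistry, and a free primary hydroxyl would compete with the C2 hydroxyl for the formyl group in the key step. One type of protecting group means one final operation. The demand is that fluoride touches nothing else, which holds because 14 has no other silicon, no ester and no base-sensitive stereocentre.

14 to 13: the C5–H bond is exchanged for C5–OH. A lactol at C5 is what a carbonyl-forming one-carbon insertion delivers, and C5 is not a stereocentre in 14, so the anomeric mixture costs nothing. The demand is that the Lewis-acid reduction does not ionise the benzylic C2–O1 bond.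

13 to 11, through 12: O1–C5, C4–C5 and the C3–H bond are cut, which opens the ring, removes C5 and turns C3 and C4 into a trisubstituted alkene. Two stereocentres are traded for one alkene geometry, and the whole carbon skeleton is reduced to an open-chain allylic alcohol. The forward step must put formyl on C4 and hydrogen on C3, add both to the same face, and choose the face from the C2 carbinol. The alkene in 11 must be Z (C2 cis to the benzylic CH2), because syn addition to that isomer gives the cis C3/C4 pair. The descriptor at C2 is S in 11 and R from 12 onward only because C3 changes from sp2 to sp3 and drops below ring A in priority; the spatial arrangement is unchanged.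

11 to 9 and 10: the C2–C3 bond is cut. It joins the ring A carbinol to the alkene, gives two pieces of similar size, and makes C2 the product of an aldehyde addition that a chiral catalyst can control. The alkenyl iodide 9 must carry iodine on the future C3 (the carbon bearing the silyloxymethyl group) and cis to the benzylic CH2. The coupling must keep that geometry and select one aldehyde face.

9 to 8 to 7: the O–Si bond and then the two C–H bonds of the CH2O group are cut, which leads to an α-iodo enoate. Hydroxyl-directed anti-hydroalumination–iodination of an alkynol is not used to reach 8. That reaction places the metal, and hence iodine, on the alkyne carbon remote from the hydroxyl, here the future C4. The coupling product would then carry the ring B benzyl group on C3 and the oxygenated CH2 on C4, and the key step would give a constitutional isomer of 13.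

7 to 4 and 5, through 6: the C3=C4 double bond is cut. Olefination with an ester-stabilised ylide that already carries iodine puts the halogen on the ester-bearing carbon by construction and, with the ester trans to the chain, cis to the benzylic CH2. The demand is that the enolisable aldehyde 4 survives mildly basic conditions and that the Z isomer predominates.

4 to 3 to 2 to 1: the bond between the benzylic carbon and the future C4 is cut (a one-carbon homologation of an aromatic aldehyde), then the phenol O–Si bond. This leads back to the commercial ring B aldehyde 1. The enol ether must be hydrolysed without losing the aryl silyl ether.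

## Other disconnections considered

Alternative 1: The cut is in ring B: the bond from the benzylic-side ring carbon to the ester-bearing carbon, and the bond from the methoxy-bearing carbon to a ring carbonyl. In the forward step NaOMe would add dimethyl malonate A3 to the enone A2 (Michael) and the enolate at the methoxymethyl carbon would close on a malonate ester (Claisen), giving the methoxy dione ester A1. Decarboxylation, dehydrogenation to the arene and one O-methylation would follow. In its favour, the annulation is classical anionic chemistry that needs no pressure equipment and no precious metal; on mechanistic certainty of the key step it is the better of the two plans. Against it, A2 must already contain the complete tetrahydrofuran with all three stereocentres, so the real difficulty is left unsolved. After aromatisation the two ring B oxygens flanking the methoxy group are equivalent, so a single methylation is statistical. The dehydrogenation must also spare an electron-rich benzylic ether. Ring B is available as 1, so building it costs at least four extra steps; on step economy and on stereochemistry the chosen plan is clearly ahead.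

Alternative 2: The cuts are O1–C2, C3–C4 and the bond from ring B to the exocyclic carbon. In the forward step the potassium alkoxide of propargyl alcohol A7 adds to the arylidene malonate A5. The malonate anion then attacks the alkyne activated by the arylpalladium iodide formed from A6, zerovalent palladium (Pd2(dba)3) and a chiral bisphosphine (5-exo-dig), and reductive elimination gives the benzylidene tetrahydrofuran diester A4. Dealkoxycarbonylation, hydrogenation of the exocyclic alkene with debenzylation, and ester reduction would finish the synthesis. In its favour, three simple partners give the whole skeleton in one step, and hydrogenation anti to the C3 substituent should give the cis C3/C4 pair. On convergence and step count (about five steps) this alternative is better than the chosen plan. Against it, C2 is formed in a reversible oxa-Michael step away from the metal. The chiral ligand can act only by selecting between equilibrating enantiomeric anions in the cyclisation, so absolute control is remote. The relative configuration is spread over two later steps (protonation at C3, hydrogenation at C4), and hydrogenolysis conditions threaten the C2–O1 bond. The chosen plan sets C2 by a catalyst-controlled addition and relays it to C3 and C4 in one stereospecific event, at the price of a longer linear sequence.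

Alternative 3: The cuts are C2–C3 and C4–C5. In the forward step CsF would convert the α-chloro silylmethyl ether A10 by 1,3-elimination into an aryl-substituted carbonyl ylide, which adds across the alkene of the chiral butenolide A9 anti to its aryl group to give the cis-fused cycloadduct A8. Hydrogenolysis of the benzylic lactone C–O bond (with loss of the benzyl ether) and reduction of the resulting acid would follow. In its favour, the ring and two C–C bonds form in one step, and the cis C3/C4 pair follows from suprafacial addition to a ring alkene. On this point it equals the chosen plan, and it is somewhat shorter. Against it, nothing secures the orientation of the unsymmetrical ylide or the exo placement of ring A that 2,3-trans requires. A10 is an α-chloro ether at an electron-rich benzylic carbon and will ionise readily. The γ-proton of A9 is acidic, so fluoride may racemise it. The final hydrogenolysis must distinguish two benzylic C–O bonds. In the chosen plan the regiochemistry follows from the substitution of the alkene and C2 is fixed independently.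

Key step: step 8

Assumption: in step 7 the antipode of the chiral ligand that gives the (S)-carbinol is used; which antipode that is must be assigned on the first batch (MTPA esters), because no safe prediction exists for an α-branched alkenyl iodide with an aromatic aldehyde.

## Route

Step 1
Reactants: 1 3-hydroxy-4,5-dimethoxybenzaldehyde
Product: 2 3-[(tert-butyldimethylsilyl)oxy]-4,5-dimethoxybenzaldehyde
Conditions: TBSCl, imidazole, DMF, 0 °C → rt
Reagents that add atoms: tert-butyldimethylsilyl chloride, CC(C)(C)[Si](C)(C)Cl
Why: Silyl ether formation on a phenol; the aryl silyl ether masks the acidic hydroxyl for the ylide, hydride and organometal steps and should leave with the second silyl group at the end.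

Step 2
Reactants: 2 3-[(tert-butyldimethylsilyl)oxy]-4,5-dimethoxybenzaldehyde
Product: 3 tert-butyl{2,3-dimethoxy-5-[2-methoxyethenyl]phenoxy}dimethylsilane (E/Z mixture)
Conditions: Ph3P(CH2OMe)Cl, NaN(SiMe3)2, THF, 0 °C; then 2, 0 °C → rt
Reagents that add atoms: (methoxymethyl)triphenylphosphonium chloride, COC[P+](c1ccccc1)(c1ccccc1)c1ccccc1.[Cl-]
Why: Wittig methoxymethylenation of an aromatic aldehyde; the non-nucleophilic amide base should spare the aryl silyl ether, and the geometry of the enol ether is irrelevant because both isomers hydrolyse to the same aldehyde.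

Step 3
Reactants: 3 tert-butyl{2,3-dimethoxy-5-[2-methoxyethenyl]phenoxy}dimethylsilane
Product: 4 2-{3-[(tert-butyldimethylsilyl)oxy]-4,5-dimethoxyphenyl}acetaldehyde
Conditions: HCO2H, H2O, CH2Cl2, 0 °C → rt; used at once
Reagents that add atoms: water, O
Why: Acid-catalysed enol ether hydrolysis (protonation on carbon, hemiacetal, loss of methanol) completes the one-carbon homologation; a carboxylic acid is chosen because aryl silyl ethers tolerate it and because the arylacetaldehyde condenses with itself under stronger acid.

Step 4
Reactants: 4 2-{3-[(tert-butyldimethylsilyl)oxy]-4,5-dimethoxyphenyl}acetaldehyde; 5 ethyl 2-(triphenyl-λ5-phosphanylidene)acetate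
Product: 7 ethyl (Z)-4-{3-[(tert-butyldimethylsilyl)oxy]-4,5-dimethoxyphenyl}-2-iodobut-2-enoate, via iodo ylide 6 (not isolated)
Conditions: 5, NIS, CH2Cl2, −20 °C; then K2CO3, 4, −20 °C → rt
Reagents that add atoms: N-iodosuccinimide, O=C1CCC(=O)N1I
Why: Wittig olefination with an α-iodinated stabilised ylide, made in the flask by electrophilic iodination of 5; as with other ester-stabilised ylides the ester should end trans to the chain, which places iodine cis to the benzylic CH2 (Z) and on the carbon that becomes C3.

Step 5
Reactants: 7 ethyl (Z)-4-{3-[(tert-butyldimethylsilyl)oxy]-4,5-dimethoxyphenyl}-2-iodobut-2-enoate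
Product: 8 (Z)-4-{3-[(tert-butyldimethylsilyl)oxy]-4,5-dimethoxyphenyl}-2-iodobut-2-en-1-ol
Conditions: i-Bu2AlH (2.5 equiv), CH2Cl2, −78 °C; aq. KNaC4H4O6 (potassium sodium tartrate)
Reagents that add atoms: none
Why: 1,2-Reduction of an α,β-unsaturated ester to the allylic alcohol by an aluminium hydride; the alkenyl iodide and the aryl silyl ether are inert at −78 °C and the alkene geometry is not touched.

Step 6
Reactants: 8 (Z)-4-{3-[(tert-butyldimethylsilyl)oxy]-4,5-dimethoxyphenyl}-2-iodobut-2-en-1-ol
Product: 9 (Z)-tert-butyl[(4-{3-[(tert-butyldimethylsilyl)oxy]-4,5-dimethoxyphenyl}-2-iodobut-2-en-1-yl)oxy]dimethylsilane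
Conditions: TBSCl, imidazole, DMF, 0 °C → rt
Reagents that add atoms: tert-butyldimethylsilyl chloride, CC(C)(C)[Si](C)(C)Cl
Why: Silyl ether formation on the primary allylic alcohol; it keeps this hydroxyl from competing for the formyl group in step 8 and matches the phenol protection, so that one fluoride treatment removes both.

Step 7
Reactants: 9 (Z)-tert-butyl[(4-{3-[(tert-butyldimethylsilyl)oxy]-4,5-dimethoxyphenyl}-2-iodobut-2-en-1-yl)oxy]dimethylsilane; 10 3,4,5-trimethoxybenzaldehyde
Product: 11 (S,Z)-2-{[(tert-butyldimethylsilyl)oxy]methyl}-4-{3-[(tert-butyldimethylsilyl)oxy]-4,5-dimethoxyphenyl}-1-(3,4,5-trimethoxyphenyl)but-2-en-1-ol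
Conditions: CrCl2 (10 mol %), chiral 2-(oxazolin-2-yl)aryl sulfonamide ligand (11 mol %), Et3N; NiCl2·(2,9-dimethyl-1,10-phenanthroline) (2 mol %), Mn, Zr(Cp)2Cl2, LiCl, MeCN, rt
Reagents that add atoms: none
Why: Catalytic asymmetric Nozaki–Hiyama–Kishi reaction: zerovalent nickel inserts into the C–I bond, the alkenyl group passes to trivalent chromium and adds to the aldehyde inside the chiral ligand sphere, which selects the aldehyde face and sets C2. The α-substituted alkenyl metal should keep its geometry, so C2 ends cis to the benzylic CH2; Mn returns chromium to the divalent state and Zr(Cp)2Cl2 frees it from the product alkoxide.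

Step 8
Reactants: 11 (S,Z)-2-{[(tert-butyldimethylsilyl)oxy]methyl}-4-{3-[(tert-butyldimethylsilyl)oxy]-4,5-dimethoxyphenyl}-1-(3,4,5-trimethoxyphenyl)but-2-en-1-ol
Product: 13 (2R,3S,4S)-4-{3-[(tert-butyldimethylsilyl)oxy]-4,5-dimethoxybenzyl}-3-{[(tert-butyldimethylsilyl)oxy]methyl}-2-(3,4,5-trimethoxyphenyl)tetrahydrofuran-5-ol (ring locants as defined above; C5 epimers), via hydroxy aldehyde 12 (not isolated)
Conditions: Rh(acac)(CO)2 (3 mol %), P(O-2,4-t-Bu2C6H3)3 (12 mol %), CO/H2 (1:1, 40 bar), toluene, 70 °C
Reagents that add atoms: carbon monoxide, [C-]#[O+]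
Why: This is rhodium-catalysed hydroformylation of an allylic alcohol with lactol formation in the same flask, a known reaction type; the bulky phosphite gives a monoligated, weakly donating rhodium hydride that can engage a trisubstituted alkene. The hydride adds syn across C3=C4 with hydrogen to C3 and rhodium to C4, because the reverse insertion would give a tertiary alkyl rhodium and a quaternary formyl carbon; CO insertion into the C4–Rh bond and hydrogenolysis of the acyl give hydroxy aldehyde 12 (new bond C4–C5). The C2 hydroxyl then adds to the formyl carbon in a 5-exo-trig closure (new bond O1–C5); lactol 13 is an anomeric mixture of no consequence, since C5 becomes a methylene in step 9. C4 relative to C3 is fixed by the stereospecific syn addition to the Z alkene, which brings the silyloxymethyl group on C3 and the benzyl group on C4 cis on the ring. C3 relative to C2 is fixed by the face of addition: allylic 1,3-strain against the cis benzylic CH2 holds the C2–H bond in the alkene plane, so ring A covers one face and the small hydroxyl the other, and the hindered catalyst should approach on the hydroxyl face, which gives 2,3-trans. The step needs regioselectivity (secured by the substitution pattern), face selectivity (secured by the Z geometry, which makes the strain argument strong) and chemoselectivity against alkene migration toward ring B and redox isomerisation of the allylic alcohol (high CO pressure and moderate temperature keep acyl formation ahead of β-hydride elimination). C2 itself is not touched.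

Step 9
Reactants: 13 (2R,3S,4S)-4-{3-[(tert-butyldimethylsilyl)oxy]-4,5-dimethoxybenzyl}-3-{[(tert-butyldimethylsilyl)oxy]methyl}-2-(3,4,5-trimethoxyphenyl)tetrahydrofuran-5-ol
Product: 14 tert-butyl{[(2R,3S,4S)-4-{3-[(tert-butyldimethylsilyl)oxy]-4,5-dimethoxybenzyl}-2-(3,4,5-trimethoxyphenyl)tetrahydrofuran-3-yl]methoxy}dimethylsilane
Conditions: Et3SiH (5 equiv), BF3·OEt2 (2 equiv), CH2Cl2, −78 °C → −40 °C
Reagents that add atoms: none
Why: Ionic hydrogenation of a lactol: BF3 ionises the anomeric C5–OH to the cyclic oxocarbenium ion and the silane reduces it to the C5 methylene, with no stereocentre created. With the silane present before the Lewis acid at −78 °C, hydride capture should outrun ionisation of the benzylic C2–O1 bond and loss of the silyl ethers.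

Step 10
Reactants: 14 tert-butyl{[(2R,3S,4S)-4-{3-[(tert-butyldimethylsilyl)oxy]-4,5-dimethoxybenzyl}-2-(3,4,5-trimethoxyphenyl)tetrahydrofuran-3-yl]methoxy}dimethylsilane
Product: 15 [(2R,3S,4S)-4-(3-hydroxy-4,5-dimethoxybenzyl)-2-(3,4,5-trimethoxyphenyl)tetrahydrofuran-3-yl]methanol
Conditions: TBAF, AcOH (buffer), THF, 0 °C → rt
Reagents that add atoms: none
Why: Fluoride-induced cleavage of both Si–O bonds (aryl and primary alkyl silyl ether) in one operation; the buffer protects the liberated phenoxide from air oxidation and nothing else in the molecule responds to fluoride.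

## Compound list

1 | 3-hydroxy-4,5-dimethoxybenzaldehyde | COc1cc(C=O)cc(O)c1OC | starting material
2 | 3-[(tert-butyldimethylsilyl)oxy]-4,5-dimethoxybenzaldehyde | COc1cc(C=O)cc(O[Si](C)(C)C(C)(C)C)c1OC | intermediate
3 | tert-butyl{2,3-dimethoxy-5-[2-methoxyethenyl]phenoxy}dimethylsilane (E/Z mixture) | COC=Cc1cc(OC)c(OC)c(O[Si](C)(C)C(C)(C)C)c1 | intermediate
4 | 2-{3-[(tert-butyldimethylsilyl)oxy]-4,5-dimethoxyphenyl}acetaldehyde | O=CCc1cc(OC)c(OC)c(O[Si](C)(C)C(C)(C)C)c1 | intermediate
5 | ethyl 2-(triphenyl-λ5-phosphanylidene)acetate | CCOC(=O)C=P(c1ccccc1)(c1ccccc1)c1ccccc1 | starting material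
6 | ethyl 2-iodo-2-(triphenyl-λ5-phosphanylidene)acetate (iodo ylide, not isolated) | CCOC(=O)C(I)=P(c1ccccc1)(c1ccccc1)c1ccccc1 | intermediate
7 | ethyl (Z)-4-{3-[(tert-butyldimethylsilyl)oxy]-4,5-dimethoxyphenyl}-2-iodobut-2-enoate | CCOC(=O)/C(I)=C/Cc1cc(OC)c(OC)c(O[Si](C)(C)C(C)(C)C)c1 | intermediate
8 | (Z)-4-{3-[(tert-butyldimethylsilyl)oxy]-4,5-dimethoxyphenyl}-2-iodobut-2-en-1-ol | OC/C(I)=C/Cc1cc(OC)c(OC)c(O[Si](C)(C)C(C)(C)C)c1 | intermediate
9 | (Z)-tert-butyl[(4-{3-[(tert-butyldimethylsilyl)oxy]-4,5-dimethoxyphenyl}-2-iodobut-2-en-1-yl)oxy]dimethylsilane | CC(C)(C)[Si](C)(C)OC/C(I)=C/Cc1cc(OC)c(OC)c(O[Si](C)(C)C(C)(C)C)c1 | intermediate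
10 | 3,4,5-trimethoxybenzaldehyde | COc1cc(C=O)cc(OC)c1OC | starting material
11 | (S,Z)-2-{[(tert-butyldimethylsilyl)oxy]methyl}-4-{3-[(tert-butyldimethylsilyl)oxy]-4,5-dimethoxyphenyl}-1-(3,4,5-trimethoxyphenyl)but-2-en-1-ol | O[C@@H](c1cc(OC)c(OC)c(OC)c1)/C(CO[Si](C)(C)C(C)(C)C)=C\Cc1cc(OC)c(OC)c(O[Si](C)(C)C(C)(C)C)c1 | intermediate
12 | (2S,3S,4R)-2-{3-[(tert-butyldimethylsilyl)oxy]-4,5-dimethoxybenzyl}-3-{[(tert-butyldimethylsilyl)oxy]methyl}-4-hydroxy-4-(3,4,5-trimethoxyphenyl)butanal (not isolated) | COc1cc(C[C@H](C=O)[C@@H](CO[Si](C)(C)C(C)(C)C)[C@@H](O)c2cc(OC)c(OC)c(OC)c2)cc(O[Si](C)(C)C(C)(C)C)c1OC | intermediate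
13 | (2R,3S,4S)-4-{3-[(tert-butyldimethylsilyl)oxy]-4,5-dimethoxybenzyl}-3-{[(tert-butyldimethylsilyl)oxy]methyl}-2-(3,4,5-trimethoxyphenyl)tetrahydrofuran-5-ol (C5 epimers) | COc1cc(C[C@@H]2C(O)O[C@@H](c3cc(OC)c(OC)c(OC)c3)[C@@H]2CO[Si](C)(C)C(C)(C)C)cc(O[Si](C)(C)C(C)(C)C)c1OC | intermediate
14 | tert-butyl{[(2R,3S,4S)-4-{3-[(tert-butyldimethylsilyl)oxy]-4,5-dimethoxybenzyl}-2-(3,4,5-trimethoxyphenyl)tetrahydrofuran-3-yl]methoxy}dimethylsilane | COc1cc(C[C@@H]2CO[C@@H](c3cc(OC)c(OC)c(OC)c3)[C@@H]2CO[Si](C)(C)C(C)(C)C)cc(O[Si](C)(C)C(C)(C)C)c1OC | intermediate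
15 | [(2R,3S,4S)-4-(3-hydroxy-4,5-dimethoxybenzyl)-2-(3,4,5-trimethoxyphenyl)tetrahydrofuran-3-yl]methanol | COc1cc(C[C@@H]2CO[C@@H](c3cc(OC)c(OC)c(OC)c3)[C@@H]2CO)cc(O)c1OC | target

## Step count and least certain steps

Total: 10 steps. Longest linear sequence: 10 steps (1 to 15); 5 and 10 are bought.

**Step 8 (key step).** Insertion into a trisubstituted alkene flanked by two branched carbons may be slow. β-Hydride elimination could then move the double bond into conjugation with ring B or isomerise the allylic alcohol to a ketone, and the face preference from allylic strain alone may be incomplete. The fallback sets out from 11 and binds the catalyst to the substrate.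
- Esterification with 2-(diphenylphosphanyl)benzoic acid (DCC, DMAP, CH2Cl2) would give the phosphine ester F1.
- Hydroformylation directed by the tethered phosphine (Rh(acac)(CO)2, P(OPh)3, CO/H2 20 bar, toluene, 40–50 °C) should deliver rhodium to C4 from the face of the ester oxygen, the same face as in step 8, under much milder conditions, giving the formyl ester F2.
- i-Bu2AlH (CH2Cl2, −78 °C → 0 °C) would reduce the formyl group and cleave the ester to the diol F3.
- TsCl, Et3N and catalytic DMAP would sulfonylate the primary hydroxyl to the tosylate F4, which should close by SN2 attack of the C2 hydroxyl on C5 with C2 untouched. No strong base is used, so a 1,3-silyl shift from the primary oxygen to a C2 alkoxide cannot compete.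
- The path comes back at 14 and by-passes 13 and the Lewis-acid reduction of step 9.

**Step 7.** Enantioface selection may be insufficient for an aromatic aldehyde with an α-branched alkenyl iodide, a ligand-free background addition or reductive dimerisation of 10 by low-valent chromium may intervene, and the alkenyl metal may lose some geometry. The fallback sets out from 9 and 10 and separates bond formation from stereocontrol.
- Iodine–lithium exchange (t-BuLi, Et2O, −78 °C) would give the configurationally stable alkenyllithium F5.
- Addition to 10 gives the alcohol as the racemate F6.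
- Dess–Martin periodinane with NaHCO3 would oxidise it to the enone F7.
- Corey–Bakshi–Shibata reduction (2-methyl oxazaborolidine of the appropriate antipode, catecholborane, toluene, −78 °C) would return 11. The reduction depends on the catalyst distinguishing the flat aryl group from the twisted, α-branched alkenyl group.

**Step 4.** The Z preference may be incomplete, residual non-iodinated ylide may give the iodine-free enoate, and 4 may condense with itself or the new double bond may drift toward ring B under the carbonate. The fallback sets out from 2, avoids 3, 4 and 7, and fixes the geometry by an anti addition to an alkyne.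
- NaBH4 (MeOH/THF, 0 °C) would give the benzyl alcohol F8.
- CBr4/PPh3 (Appel reaction) would give the benzyl bromide F9.
- Coupling with the bis-magnesium derivative of propargyl alcohol (propargyl alcohol, EtMgBr 2 equiv, CuCl cat., THF, 50 °C) would give the butynol F10.
- Hydroxyl-directed trans-hydrostannation (Bu3SnH, [Cp*RuCl]4 cat., CH2Cl2, rt) should place tin on the carbon next to the CH2OH group and anti to the new hydrogen, giving the stannane F11. This is the regiochemistry that hydroalumination does not provide.
- I2 (CH2Cl2, 0 °C) replaces tin by iodine with retention, and the path comes back at 8.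

**Step 3.** The electron-rich arylacetaldehyde may enolise, condense or oxidise in air under acid, and the aryl silyl ether may be partly lost. The fallback sets out from 2 and generates the aldehyde by oxidation under neutral conditions.
- Wittig methylenation (Ph3PCH3Br, NaN(SiMe3)2, THF) would give the styrene F12.
- Hydroboration with 9-BBN and oxidation with H2O2 buffered at pH 7 would give the arylethanol F13.
- Dess–Martin periodinane with NaHCO3 would give 4, where the path comes back.

## Further compounds

F1 | step 8 | (S,Z)-2-{[(tert-butyldimethylsilyl)oxy]methyl}-4-{3-[(tert-butyldimethylsilyl)oxy]-4,5-dimethoxyphenyl}-1-(3,4,5-trimethoxyphenyl)but-2-en-1-yl 2-(diphenylphosphanyl)benzoate | O=C(O[C@@H](c1cc(OC)c(OC)c(OC)c1)/C(CO[Si](C)(C)C(C)(C)C)=C\Cc1cc(OC)c(OC)c(O[Si](C)(C)C(C)(C)C)c1)c1ccccc1P(c1ccccc1)c1ccccc1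
F2 | step 8 | (1R,2S,3S)-3-{3-[(tert-butyldimethylsilyl)oxy]-4,5-dimethoxybenzyl}-2-{[(tert-butyldimethylsilyl)oxy]methyl}-4-oxo-1-(3,4,5-trimethoxyphenyl)butyl 2-(diphenylphosphanyl)benzoate | COc1cc(C[C@H](C=O)[C@@H](CO[Si](C)(C)C(C)(C)C)[C@@H](OC(=O)c2ccccc2P(c2ccccc2)c2ccccc2)c2cc(OC)c(OC)c(OC)c2)cc(O[Si](C)(C)C(C)(C)C)c1OC
F3 | step 8 | (1R,2S,3S)-3-{3-[(tert-butyldimethylsilyl)oxy]-4,5-dimethoxybenzyl}-2-{[(tert-butyldimethylsilyl)oxy]methyl}-1-(3,4,5-trimethoxyphenyl)butane-1,4-diol | COc1cc(C[C@H](CO)[C@@H](CO[Si](C)(C)C(C)(C)C)[C@@H](O)c2cc(OC)c(OC)c(OC)c2)cc(O[Si](C)(C)C(C)(C)C)c1OC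
F4 | step 8 | (2S,3S,4R)-2-{3-[(tert-butyldimethylsilyl)oxy]-4,5-dimethoxybenzyl}-3-{[(tert-butyldimethylsilyl)oxy]methyl}-4-hydroxy-4-(3,4,5-trimethoxyphenyl)butyl 4-methylbenzenesulfonate | COc1cc(C[C@H](COS(=O)(=O)c2ccc(C)cc2)[C@@H](CO[Si](C)(C)C(C)(C)C)[C@@H](O)c2cc(OC)c(OC)c(OC)c2)cc(O[Si](C)(C)C(C)(C)C)c1OC
F5 | step 7 | (E)-{1-[(tert-butyldimethylsilyl)oxy]-4-{3-[(tert-butyldimethylsilyl)oxy]-4,5-dimethoxyphenyl}but-2-en-2-yl}lithium | [Li]/C(CO[Si](C)(C)C(C)(C)C)=C\Cc1cc(OC)c(OC)c(O[Si](C)(C)C(C)(C)C)c1
F6 | step 7 | racemic (Z)-2-{[(tert-butyldimethylsilyl)oxy]methyl}-4-{3-[(tert-butyldimethylsilyl)oxy]-4,5-dimethoxyphenyl}-1-(3,4,5-trimethoxyphenyl)but-2-en-1-ol | OC(c1cc(OC)c(OC)c(OC)c1)/C(CO[Si](C)(C)C(C)(C)C)=C\Cc1cc(OC)c(OC)c(O[Si](C)(C)C(C)(C)C)c1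
F7 | step 7 | (Z)-2-{[(tert-butyldimethylsilyl)oxy]methyl}-4-{3-[(tert-butyldimethylsilyl)oxy]-4,5-dimethoxyphenyl}-1-(3,4,5-trimethoxyphenyl)but-2-en-1-one | O=C(c1cc(OC)c(OC)c(OC)c1)/C(CO[Si](C)(C)C(C)(C)C)=C\Cc1cc(OC)c(OC)c(O[Si](C)(C)C(C)(C)C)c1
F8 | step 4 | {3-[(tert-butyldimethylsilyl)oxy]-4,5-dimethoxyphenyl}methanol | OCc1cc(OC)c(OC)c(O[Si](C)(C)C(C)(C)C)c1
F9 | step 4 | [5-(bromomethyl)-2,3-dimethoxyphenoxy](tert-butyl)dimethylsilane | BrCc1cc(OC)c(OC)c(O[Si](C)(C)C(C)(C)C)c1
F10 | step 4 | 4-{3-[(tert-butyldimethylsilyl)oxy]-4,5-dimethoxyphenyl}but-2-yn-1-ol | OCC#CCc1cc(OC)c(OC)c(O[Si](C)(C)C(C)(C)C)c1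
F11 | step 4 | (Z)-4-{3-[(tert-butyldimethylsilyl)oxy]-4,5-dimethoxyphenyl}-2-(tributylstannyl)but-2-en-1-ol | OC/C(=C/Cc1cc(OC)c(OC)c(O[Si](C)(C)C(C)(C)C)c1)[Sn](CCCC)(CCCC)CCCC
F12 | step 3 | tert-butyl(5-ethenyl-2,3-dimethoxyphenoxy)dimethylsilane | C=Cc1cc(OC)c(OC)c(O[Si](C)(C)C(C)(C)C)c1
F13 | step 3 | 2-{3-[(tert-butyldimethylsilyl)oxy]-4,5-dimethoxyphenyl}ethan-1-ol | OCCc1cc(OC)c(OC)c(O[Si](C)(C)C(C)(C)C)c1
A1 | alternative 1 | methyl 3-methoxy-2,4-dioxo-6-{[(3S,4S,5R)-4-{[(tert-butyldimethylsilyl)oxy]methyl}-5-(3,4,5-trimethoxyphenyl)oxolan-3-yl]methyl}cyclohexane-1-carboxylate (cyclohexane centres as a mixture) | COC(=O)C1C(=O)C(OC)C(=O)CC1C[C@@H]1CO[C@@H](c2cc(OC)c(OC)c(OC)c2)[C@@H]1CO[Si](C)(C)C(C)(C)C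
A2 | alternative 1 | (E)-1-methoxy-5-[(3S,4S,5R)-4-{[(tert-butyldimethylsilyl)oxy]methyl}-5-(3,4,5-trimethoxyphenyl)oxolan-3-yl]pent-3-en-2-one | COCC(=O)/C=C/C[C@@H]1CO[C@@H](c2cc(OC)c(OC)c(OC)c2)[C@@H]1CO[Si](C)(C)C(C)(C)C
A3 | alternative 1 | dimethyl malonate | COC(=O)CC(=O)OC
A4 | alternative 2 | dimethyl (2S,4Z)-4-[3-(benzyloxy)-4,5-dimethoxybenzylidene]-2-(3,4,5-trimethoxyphenyl)oxolane-3,3-dicarboxylate | COC(=O)C1(C(=O)OC)[C@H](c2cc(OC)c(OC)c(OC)c2)OC/C1=C\c1cc(OC)c(OC)c(OCc2ccccc2)c1
A5 | alternative 2 | dimethyl 2-(3,4,5-trimethoxybenzylidene)malonate | COC(=O)C(=Cc1cc(OC)c(OC)c(OC)c1)C(=O)OC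
A6 | alternative 2 | 1-(benzyloxy)-5-iodo-2,3-dimethoxybenzene | COc1cc(I)cc(OCc2ccccc2)c1OC
A7 | alternative 2 | propargyl alcohol (prop-2-yn-1-ol) | C#CCO
A8 | alternative 3 | 3-[3-(benzyloxy)-4,5-dimethoxyphenyl]-6-(3,4,5-trimethoxyphenyl)tetrahydro-1H,3H-furo[3,4-c]furan-1-one, cis-fused, the C3 aryl group anti to the tetrahydrofuran ring, configuration as in the SMILES | O=C1O[C@@H](c2cc(OC)c(OC)c(OCc3ccccc3)c2)[C@@H]2CO[C@@H](c3cc(OC)c(OC)c(OC)c3)[C@H]12
A9 | alternative 3 | (R)-5-[3-(benzyloxy)-4,5-dimethoxyphenyl]furan-2(5H)-one | O=C1O[C@@H](c2cc(OC)c(OC)c(OCc3ccccc3)c2)C=C1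
A10 | alternative 3 | 5-{chloro[(trimethylsilyl)methoxy]methyl}-1,2,3-trimethoxybenzene | COc1cc(C(Cl)OC[Si](C)(C)C)cc(OC)c1OC
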